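**Strategy.** The route rests on cutting the C7–C8 bond of the carbocycle (C4a–C5–C6–C7–C8–C8a). The tertiary α-ketol C8(=O)–C7(OH)(CH3) beside the C6 carbinol is the retron of an aldehyde–ketone benzoin reaction. A chiral triazolylidene carbene turns the C8 aldehyde of an open-chain keto aldehyde into an acyl anion equivalent that adds to the C7 methyl ketone. In one operation this closes the six-membered ring, forms C7–C8 and sets the quaternary C7 carbinol cis to the C6 oxygen. The precursor, made from (R)-malic acid, carries the C6 silyl ether, the C7 methyl ketone, a dioxolane at C4a and the C8 aldehyde; the pyran ring and the orsellinate follow.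

Key step: step 8

Remark on numbering and configuration: atom labels C1–C8a are those of the isochromene core of the target. The target is (6R,7R) with the C7 hydroxyl cis to the C6 ester oxygen, and C6 is C2 of (R)-malic acid carried through unchanged.

Remark on precursor design: the keto aldehyde is released in its last step by oxidising two alcohols at once. No step therefore has to reduce an ester beside a ketone, and the β-ketal aldehyde never meets hydride or strong base. The bulky, non-chelating TBS ether is kept at C6 because it reinforces the catalyst.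

Assumption: the (5aR,10bS) antipode of the aminoindanol-derived triazolium salt is taken as the one that directs Si-face attack on the C7 ketone; if the sense proves opposite, the (5aS,10bR) salt is used with nothing else changed.

Step 1
Reactants: 1 (R)-malic acid
Product: 3 (3R)-3-hydroxy-4-methoxy-4-oxobutanoic acid, via O-trifluoroacetylmalic anhydride 2 (not isolated)
Conditions: TFAA (neat), 0 °C → rt; evaporate; MeOH, 0 °C → rt; evaporate
Reagents that add atoms: methanol CO; trifluoroacetic anhydride O=C(OC(=O)C(F)(F)F)C(F)(F)F (trifluoroacetyl group of intermediate 2 only)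
Why: Cyclic anhydride formation and regioselective alcoholysis, in which methanol opens the O-acylated anhydride at the more electrophilic carbonyl next to the acyloxy group (C1) and also methanolyses the trifluoroacetate, so the two carboxyls are told apart without touching the stereocentre.

Step 2
Reactants: 3 (3R)-3-hydroxy-4-methoxy-4-oxobutanoic acid
Product: 5 (3R)-3-[(tert-butyldimethylsilyl)oxy]-4-methoxy-4-oxobutanoic acid, via TBS ester 4 (not isolated)
Conditions: TBSCl (2.3 equiv), imidazole, DMF, rt; then AcOH/THF/H2O, rt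
Reagents that add atoms: tert-butyldimethylsilyl chloride CC(C)(C)[Si](C)(C)Cl
Why: Silylation of alcohol and acid followed by selective hydrolysis of the labile silyl ester, which leaves the secondary TBS ether in place.

Step 3
Reactants: 5 (3R)-3-[(tert-butyldimethylsilyl)oxy]-4-methoxy-4-oxobutanoic acid; 6 mono-tert-butyl malonate
Product: 9 6-tert-butyl 1-methyl (2R)-2-[(tert-butyldimethylsilyl)oxy]-4-oxohexanedioate, via acyl imidazolide 7 (not isolated), via acylmalonic half ester 8 (not isolated)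
Conditions: CDI, THF, rt; then 6, MgCl2, Et3N, THF/MeCN, rt → 40 °C; aq. citric acid
Reagents that add atoms: 1,1'-carbonyldiimidazole O=C(n1ccnc1)n1ccnc1 (imidazolyl group of intermediate 7 only)
Why: Masamune–Brooks homologation, in which the magnesium enolate of the malonate half ester is C-acylated by the acyl imidazolide and decarboxylates to the β-keto ester under near-neutral conditions that should avoid β-elimination of the silyloxy group and attack on the methyl ester.

Step 4
Reactants: 9 6-tert-butyl 1-methyl (2R)-2-[(tert-butyldimethylsilyl)oxy]-4-oxohexanedioate; 10 1,2-bis(trimethylsilyloxy)ethane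
Product: 11 methyl (2R)-3-[2-(2-tert-butoxy-2-oxoethyl)-1,3-dioxolan-2-yl]-2-[(tert-butyldimethylsilyl)oxy]propanoate
Conditions: TMSOTf (5 mol%), CH2Cl2, −78 → −20 °C; pyridine quench
Reagents that add atoms: none
Why: Noyori ketalisation, an aprotic low-temperature transfer of the glycol unit to the ketone that should spare the TBS ether, both esters and the stereocentre.

Step 5
Reactants: 11 methyl (2R)-3-[2-(2-tert-butoxy-2-oxoethyl)-1,3-dioxolan-2-yl]-2-[(tert-butyldimethylsilyl)oxy]propanoate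
Product: 13 tert-butyl 2-{2-[(2R)-2-[(tert-butyldimethylsilyl)oxy]-3-oxobutyl]-1,3-dioxolan-2-yl}acetate, via Weinreb amide 12 (not isolated)
Conditions: MeNHOMe·HCl, i-PrMgCl, THF, −20 °C; then MeMgCl, −20 → 0 °C; aq. NH4Cl
Reagents that add atoms: methylmagnesium chloride C[Mg]Cl; N,O-dimethylhydroxylamine hydrochloride CNOC.Cl (amide nitrogen unit of intermediate 12 only)
Why: One-pot ester-to-ketone conversion through a Weinreb amide, in which the chloromagnesium amide aminolyses only the unhindered methyl ester and the Grignard reagent adds once to the chelated amide while the tert-butyl ester is too hindered to react at 0 °C.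

Step 6
Reactants: 13 tert-butyl 2-{2-[(2R)-2-[(tert-butyldimethylsilyl)oxy]-3-oxobutyl]-1,3-dioxolan-2-yl}acetate
Product: 14 (2RS,3R)-3-[(tert-butyldimethylsilyl)oxy]-4-[2-(2-hydroxyethyl)-1,3-dioxolan-2-yl]butan-2-ol
Conditions: LiAlH4, Et2O, −20 → 0 °C; Rochelle salt work-up
Reagents that add atoms: none
Why: Hydride reduction of ketone and ester together, which removes any need for ester-over-ketone selectivity; the new carbinol centre is irrelevant because it is re-oxidised, and the cold non-basic work-up should prevent 1,2-silyl migration.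

Step 7
Reactants: 14 (2RS,3R)-3-[(tert-butyldimethylsilyl)oxy]-4-[2-(2-hydroxyethyl)-1,3-dioxolan-2-yl]butan-2-ol
Product: 15 2-{2-[(2R)-2-[(tert-butyldimethylsilyl)oxy]-3-oxobutyl]-1,3-dioxolan-2-yl}acetaldehyde
Conditions: Dess–Martin periodinane, pyridine, CH2Cl2, 0 °C → rt; used directly
Reagents that add atoms: none
Why: Dess–Martin oxidation of both alcohols in one operation under buffered conditions that should leave the α-silyloxy centre, the ketal and the β-ketal aldehyde intact.

Step 8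
Reactants: 15 2-{2-[(2R)-2-[(tert-butyldimethylsilyl)oxy]-3-oxobutyl]-1,3-dioxolan-2-yl}acetaldehyde
Product: 16 (8R,9R)-9-[(tert-butyldimethylsilyl)oxy]-8-hydroxy-8-methyl-1,4-dioxaspiro[4.5]decan-7-one
Conditions: (5aR,10bS)-2-(pentafluorophenyl)-5a,10b-dihydro-4H,6H-indeno[2,1-b][1,2,4]triazolo[4,3-d][1,4]oxazin-2-ium tetrafluoroborate (15 mol%), Et3N (15 mol%), toluene (0.05 M), rt
Reagents that add atoms: none
Why: N-Heterocyclic carbene catalysis (intramolecular crossed benzoin): the triazolylidene adds to the unhindered C8 aldehyde, proton transfer gives the Breslow intermediate, this acyl anion equivalent attacks the C7 ketone, and proton transfer with loss of the carbene releases the α-ketol. The closest known reaction type is the chiral triazolium-catalysed aldehyde–ketone benzoin cyclisation that gives six-membered tertiary α-ketols. The carbocycle C8–C8a–C4a–C5–C6–C7 closes in a 6-exo-trig mode. The only new stereocentre, C7, is set by the catalyst, whose antipode is chosen for attack on the Si face of the ketone, and the substrate reinforces it: in the chair-like transition state the bulky non-chelating C6 silyloxy group sits equatorial and anti to the forming bond (polar Felkin–Anh), which places the new hydroxyl cis to C6–O. The step needs carbene addition to the aldehyde only, cross- over homo-coupling, and no aldol or epimerisation; the aldehyde is unbranched while the ketone is α-branched, the ketal removes the enolisable C4a carbonyl and its gem-disubstitution favours closure, and a weak amine base at high dilution should leave C6–H and the β-ketal aldehyde alone.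

Step 9
Reactants: 16 (8R,9R)-9-[(tert-butyldimethylsilyl)oxy]-8-hydroxy-8-methyl-1,4-dioxaspiro[4.5]decan-7-one
Product: 17 (4R,5R)-5-[(tert-butyldimethylsilyl)oxy]-4-hydroxy-4-methylcyclohexane-1,3-dione
Conditions: PPTS, acetone/H2O (9:1), 50 °C
Reagents that add atoms: water O
Why: Acid-catalysed ketal hydrolysis, driven by enolisation of the resulting 1,3-dione and mild enough for the hindered secondary TBS ether.

Step 10
Reactants: 17 (4R,5R)-5-[(tert-butyldimethylsilyl)oxy]-4-hydroxy-4-methylcyclohexane-1,3-dione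
Product: 18 (4R,5R)-5-[(tert-butyldimethylsilyl)oxy]-4-hydroxy-4-methyl-3-oxocyclohex-1-en-1-yl trifluoromethanesulfonate
Conditions: PhNTf2, Et3N, CH2Cl2, 0 °C → rt
Reagents that add atoms: N-phenylbis(trifluoromethanesulfonimide) O=S(=O)(N(c1ccccc1)S(=O)(=O)C(F)(F)F)C(F)(F)F
Why: Enol triflate formation from the dione enolate with a reagent that does not sulfonylate the tertiary alcohol; the C4a oxygen is the unhindered one, while the C8 oxygen is shielded by quaternary C7 and hydrogen-bonded to its hydroxyl, so the C4a triflate with the C8 ketone retained is expected.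

Step 11
Reactants: 19 (2E)-pent-2-en-4-yn-1-ol
Product: 20 tert-butyl{[(2E)-pent-2-en-4-yn-1-yl]oxy}diphenylsilane
Conditions: TBDPSCl, imidazole, CH2Cl2, 0 °C → rt
Reagents that add atoms: tert-butyldiphenylsilyl chloride CC(C)(C)[Si](Cl)(c1ccccc1)c1ccccc1
Why: Standard silylation of a primary alcohol; TBDPS is chosen because it should outlast the later acidic-fluoride removal of the C6 TBS ether.

Step 12
Reactants: 18 (4R,5R)-5-[(tert-butyldimethylsilyl)oxy]-4-hydroxy-4-methyl-3-oxocyclohex-1-en-1-yl trifluoromethanesulfonate; 20 tert-butyl{[(2E)-pent-2-en-4-yn-1-yl]oxy}diphenylsilane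
Product: 21 (5R,6R)-5-[(tert-butyldimethylsilyl)oxy]-3-{(3E)-5-[(tert-butyldiphenylsilyl)oxy]pent-3-en-1-yn-1-yl}-6-hydroxy-6-methylcyclohex-2-en-1-one
Conditions: Pd(PPh3)2Cl2 (3 mol%), CuI (6 mol%), Et3N, THF, rt
Reagents that add atoms: none
Why: Sonogashira coupling of a β-triflyloxy enone, which undergoes oxidative addition at room temperature while the tertiary alcohol and both silyl ethers stay inert.

Step 13
Reactants: 21 (5R,6R)-5-[(tert-butyldimethylsilyl)oxy]-3-{(3E)-5-[(tert-butyldiphenylsilyl)oxy]pent-3-en-1-yn-1-yl}-6-hydroxy-6-methylcyclohex-2-en-1-one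
Product: 22 (5R,6R)-5-[(tert-butyldimethylsilyl)oxy]-3-{(3E)-5-[(tert-butyldiphenylsilyl)oxy]pent-3-en-1-yn-1-yl}-6-hydroxy-2-iodo-6-methylcyclohex-2-en-1-one
Conditions: I2, pyridine, CH2Cl2, rt, dark
Reagents that add atoms: iodine II
Why: Johnson α-iodination of an enone (reversible conjugate addition of pyridine, iodination of the enolate at C8a, loss of pyridine), a method that works on β-substituted cyclohexenones; the electron-poor conjugated enyne should not take up iodine under these conditions.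

Step 14
Reactants: 22 (5R,6R)-5-[(tert-butyldimethylsilyl)oxy]-3-{(3E)-5-[(tert-butyldiphenylsilyl)oxy]pent-3-en-1-yn-1-yl}-6-hydroxy-2-iodo-6-methylcyclohex-2-en-1-one; 23 (tributylstannyl)methanol
Product: 25 (6R,7R)-6-[(tert-butyldimethylsilyl)oxy]-3-{(1E)-3-[(tert-butyldiphenylsilyl)oxy]prop-1-en-1-yl}-7-hydroxy-7-methyl-1,5,6,7-tetrahydro-8H-isochromen-8-one, via hydroxymethyl enynone 24 (not isolated)
Conditions: Pd(PPh3)4 (5 mol%), dioxane, 80 °C; then DBU (0.2 equiv), rt
Reagents that add atoms: none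
Why: Stille hydroxymethylation of the α-iodoenone followed by base-catalysed 6-endo-dig oxa-Michael (1,6-) addition of the new C1 hydroxyl to C3, the electrophilic terminus of the ynenone, and protonation at C4; 5-exo attack would need the non-electrophilic C4, and the C6 oxygen is still silylated so it cannot compete.

Step 15
Reactants: 25 (6R,7R)-6-[(tert-butyldimethylsilyl)oxy]-3-{(1E)-3-[(tert-butyldiphenylsilyl)oxy]prop-1-en-1-yl}-7-hydroxy-7-methyl-1,5,6,7-tetrahydro-8H-isochromen-8-one
Product: 26 (6R,7R)-3-{(1E)-3-[(tert-butyldiphenylsilyl)oxy]prop-1-en-1-yl}-6,7-dihydroxy-7-methyl-1,5,6,7-tetrahydro-8H-isochromen-8-one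
Conditions: HF·pyridine, pyridine, THF, 0 °C → rt
Reagents that add atoms: none
Why: Selective desilylation, in which buffered HF·pyridine should cleave the secondary TBS ether, assisted by the neighbouring hydroxyl, while the acid-stable primary TBDPS ether persists.

Step 16
Reactants: 27 orsellinic acid
Product: 28 tert-butyldimethylsilyl 2,4-bis[(tert-butyldimethylsilyl)oxy]-6-methylbenzoate
Conditions: TBSCl (3.5 equiv), imidazole, DMF, 40 °C
Reagents that add atoms: tert-butyldimethylsilyl chloride CC(C)(C)[Si](C)(C)Cl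
Why: Exhaustive silylation of both phenols and the carboxylic acid with TBSCl and imidazole.

Step 17
Reactants: 26 (6R,7R)-3-{(1E)-3-[(tert-butyldiphenylsilyl)oxy]prop-1-en-1-yl}-6,7-dihydroxy-7-methyl-1,5,6,7-tetrahydro-8H-isochromen-8-one; 28 tert-butyldimethylsilyl 2,4-bis[(tert-butyldimethylsilyl)oxy]-6-methylbenzoate
Product: 30 (6R,7R)-3-{(1E)-3-[(tert-butyldiphenylsilyl)oxy]prop-1-en-1-yl}-7-hydroxy-7-methyl-8-oxo-5,6,7,8-tetrahydro-1H-isochromen-6-yl 2,4-bis[(tert-butyldimethylsilyl)oxy]-6-methylbenzoate, via aroyl chloride 29 (not isolated)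
Conditions: 28, (COCl)2, DMF (cat.), CH2Cl2, 0 °C → rt, evaporate; then 26, DMAP, Et3N, CH2Cl2, rt → 40 °C
Reagents that add atoms: oxalyl chloride ClC(=O)C(Cl)=O (chlorine of intermediate 29 only)
Why: Direct conversion of the silyl ester into the acid chloride under neutral conditions (no free HCl, so the aryl silyl ethers survive), then DMAP-catalysed acylation of the secondary C6 hydroxyl in preference to the tertiary C7 hydroxyl; C6 keeps its configuration because its C–O bond is not broken.

Step 18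
Reactants: 30 (6R,7R)-3-{(1E)-3-[(tert-butyldiphenylsilyl)oxy]prop-1-en-1-yl}-7-hydroxy-7-methyl-8-oxo-5,6,7,8-tetrahydro-1H-isochromen-6-yl 2,4-bis[(tert-butyldimethylsilyl)oxy]-6-methylbenzoate
Product: 31 entonaemin A
Conditions: TBAF, AcOH (1:1), THF, 0 °C → rt
Reagents that add atoms: none
Why: Fluoride-mediated global desilylation of the two aryl TBS ethers and the primary TBDPS ether, buffered with acetic acid to suppress O6→O7 acyl migration and α-ketol rearrangement.

**Compound list**

1 | (R)-malic acid | O[C@H](CC(=O)O)C(=O)O | starting material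
2 | (3R)-2,5-dioxooxolan-3-yl trifluoroacetate (O-trifluoroacetylmalic anhydride) | O=C(O[C@@H]1CC(=O)OC1=O)C(F)(F)F | intermediate
3 | (3R)-3-hydroxy-4-methoxy-4-oxobutanoic acid | O[C@H](CC(=O)O)C(=O)OC | intermediate
4 | tert-butyldimethylsilyl (3R)-3-[(tert-butyldimethylsilyl)oxy]-4-methoxy-4-oxobutanoate | CC(C)(C)[Si](C)(C)O[C@H](CC(=O)O[Si](C)(C)C(C)(C)C)C(=O)OC | intermediate
5 | (3R)-3-[(tert-butyldimethylsilyl)oxy]-4-methoxy-4-oxobutanoic acid | CC(C)(C)[Si](C)(C)O[C@H](CC(=O)O)C(=O)OC | intermediate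
6 | mono-tert-butyl malonate (3-tert-butoxy-3-oxopropanoic acid) | CC(C)(C)OC(=O)CC(=O)O | starting material
7 | methyl (2R)-2-[(tert-butyldimethylsilyl)oxy]-4-(1H-imidazol-1-yl)-4-oxobutanoate | CC(C)(C)[Si](C)(C)O[C@H](CC(=O)n1ccnc1)C(=O)OC | intermediate
8 | (5R)-2-(tert-butoxycarbonyl)-5-[(tert-butyldimethylsilyl)oxy]-6-methoxy-3,6-dioxohexanoic acid | CC(C)(C)[Si](C)(C)O[C@H](CC(=O)C(C(=O)O)C(=O)OC(C)(C)C)C(=O)OC | intermediate
9 | 6-tert-butyl 1-methyl (2R)-2-[(tert-butyldimethylsilyl)oxy]-4-oxohexanedioate | CC(C)(C)[Si](C)(C)O[C@H](CC(=O)CC(=O)OC(C)(C)C)C(=O)OC | intermediate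
10 | 1,2-bis(trimethylsilyloxy)ethane | C[Si](C)(C)OCCO[Si](C)(C)C | starting material
11 | methyl (2R)-3-[2-(2-tert-butoxy-2-oxoethyl)-1,3-dioxolan-2-yl]-2-[(tert-butyldimethylsilyl)oxy]propanoate | CC(C)(C)[Si](C)(C)O[C@H](CC1(CC(=O)OC(C)(C)C)OCCO1)C(=O)OC | intermediate
12 | tert-butyl 2-{2-[(2R)-2-[(tert-butyldimethylsilyl)oxy]-3-[methoxy(methyl)amino]-3-oxopropyl]-1,3-dioxolan-2-yl}acetate | CON(C)C(=O)[C@H](O[Si](C)(C)C(C)(C)C)CC1(CC(=O)OC(C)(C)C)OCCO1 | intermediate
13 | tert-butyl 2-{2-[(2R)-2-[(tert-butyldimethylsilyl)oxy]-3-oxobutyl]-1,3-dioxolan-2-yl}acetate | CC(=O)[C@H](O[Si](C)(C)C(C)(C)C)CC1(CC(=O)OC(C)(C)C)OCCO1 | intermediate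
14 | (2RS,3R)-3-[(tert-butyldimethylsilyl)oxy]-4-[2-(2-hydroxyethyl)-1,3-dioxolan-2-yl]butan-2-ol | CC(O)[C@H](O[Si](C)(C)C(C)(C)C)CC1(CCO)OCCO1 | intermediate
15 | 2-{2-[(2R)-2-[(tert-butyldimethylsilyl)oxy]-3-oxobutyl]-1,3-dioxolan-2-yl}acetaldehyde | CC(=O)[C@H](O[Si](C)(C)C(C)(C)C)CC1(CC=O)OCCO1 | intermediate
16 | (8R,9R)-9-[(tert-butyldimethylsilyl)oxy]-8-hydroxy-8-methyl-1,4-dioxaspiro[4.5]decan-7-one | CC(C)(C)[Si](C)(C)O[C@@H]1CC2(OCCO2)CC(=O)[C@]1(C)O | intermediate
17 | (4R,5R)-5-[(tert-butyldimethylsilyl)oxy]-4-hydroxy-4-methylcyclohexane-1,3-dione | CC(C)(C)[Si](C)(C)O[C@@H]1CC(=O)CC(=O)[C@]1(C)O | intermediate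
18 | (4R,5R)-5-[(tert-butyldimethylsilyl)oxy]-4-hydroxy-4-methyl-3-oxocyclohex-1-en-1-yl trifluoromethanesulfonate | CC(C)(C)[Si](C)(C)O[C@@H]1CC(OS(=O)(=O)C(F)(F)F)=CC(=O)[C@]1(C)O | intermediate
19 | (2E)-pent-2-en-4-yn-1-ol | C#C/C=C/CO | starting material
20 | tert-butyl{[(2E)-pent-2-en-4-yn-1-yl]oxy}diphenylsilane | C#C/C=C/CO[Si](c1ccccc1)(c1ccccc1)C(C)(C)C | intermediate
21 | (5R,6R)-5-[(tert-butyldimethylsilyl)oxy]-3-{(3E)-5-[(tert-butyldiphenylsilyl)oxy]pent-3-en-1-yn-1-yl}-6-hydroxy-6-methylcyclohex-2-en-1-one | CC(C)(C)[Si](C)(C)O[C@@H]1CC(C#C/C=C/CO[Si](c2ccccc2)(c2ccccc2)C(C)(C)C)=CC(=O)[C@]1(C)O | intermediate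
22 | (5R,6R)-5-[(tert-butyldimethylsilyl)oxy]-3-{(3E)-5-[(tert-butyldiphenylsilyl)oxy]pent-3-en-1-yn-1-yl}-6-hydroxy-2-iodo-6-methylcyclohex-2-en-1-one | CC(C)(C)[Si](C)(C)O[C@@H]1CC(C#C/C=C/CO[Si](c2ccccc2)(c2ccccc2)C(C)(C)C)=C(I)C(=O)[C@]1(C)O | intermediate
23 | (tributylstannyl)methanol | CCCC[Sn](CCCC)(CCCC)CO | starting material
24 | (5R,6R)-5-[(tert-butyldimethylsilyl)oxy]-3-{(3E)-5-[(tert-butyldiphenylsilyl)oxy]pent-3-en-1-yn-1-yl}-6-hydroxy-2-(hydroxymethyl)-6-methylcyclohex-2-en-1-one | CC(C)(C)[Si](C)(C)O[C@@H]1CC(C#C/C=C/CO[Si](c2ccccc2)(c2ccccc2)C(C)(C)C)=C(CO)C(=O)[C@]1(C)O | intermediate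
25 | (6R,7R)-6-[(tert-butyldimethylsilyl)oxy]-3-{(1E)-3-[(tert-butyldiphenylsilyl)oxy]prop-1-en-1-yl}-7-hydroxy-7-methyl-1,5,6,7-tetrahydro-8H-isochromen-8-one | CC(C)(C)[Si](C)(C)O[C@@H]1CC2=C(COC(/C=C/CO[Si](c3ccccc3)(c3ccccc3)C(C)(C)C)=C2)C(=O)[C@]1(C)O | intermediate
26 | (6R,7R)-3-{(1E)-3-[(tert-butyldiphenylsilyl)oxy]prop-1-en-1-yl}-6,7-dihydroxy-7-methyl-1,5,6,7-tetrahydro-8H-isochromen-8-one | O[C@@H]1CC2=C(COC(/C=C/CO[Si](c3ccccc3)(c3ccccc3)C(C)(C)C)=C2)C(=O)[C@]1(C)O | intermediate
27 | orsellinic acid (2,4-dihydroxy-6-methylbenzoic acid) | Cc1cc(O)cc(O)c1C(=O)O | starting material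
28 | tert-butyldimethylsilyl 2,4-bis[(tert-butyldimethylsilyl)oxy]-6-methylbenzoate | Cc1cc(O[Si](C)(C)C(C)(C)C)cc(O[Si](C)(C)C(C)(C)C)c1C(=O)O[Si](C)(C)C(C)(C)C | intermediate
29 | 2,4-bis[(tert-butyldimethylsilyl)oxy]-6-methylbenzoyl chloride | Cc1cc(O[Si](C)(C)C(C)(C)C)cc(O[Si](C)(C)C(C)(C)C)c1C(Cl)=O | intermediate
30 | (6R,7R)-3-{(1E)-3-[(tert-butyldiphenylsilyl)oxy]prop-1-en-1-yl}-7-hydroxy-7-methyl-8-oxo-5,6,7,8-tetrahydro-1H-isochromen-6-yl 2,4-bis[(tert-butyldimethylsilyl)oxy]-6-methylbenzoate | Cc1cc(O[Si](C)(C)C(C)(C)C)cc(O[Si](C)(C)C(C)(C)C)c1C(=O)O[C@@H]1CC2=C(COC(/C=C/CO[Si](c3ccccc3)(c3ccccc3)C(C)(C)C)=C2)C(=O)[C@]1(C)O | intermediate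
31 | entonaemin A, (6R,7R)-7-hydroxy-3-[(1E)-3-hydroxyprop-1-en-1-yl]-7-methyl-8-oxo-5,6,7,8-tetrahydro-1H-isochromen-6-yl 2,4-dihydroxy-6-methylbenzoate | Cc1cc(O)cc(O)c1C(=O)O[C@@H]1CC2=C(COC(/C=C/CO)=C2)C(=O)[C@]1(C)O | target

**Step count and risks**

Total step count: 18 (16 on the main line, plus step 11 for the side chain and step 16 for the acyl fragment).
Longest linear sequence: 16 steps from (R)-malic acid (steps 1–10, 12–15, 17, 18).

Steps most likely to fail:

Step 8. The carbene may discriminate the two faces of the C7 ketone poorly, giving the C7 epimer. Alternatively, the enolisable β-ketal aldehyde may be consumed by aldol closure to a five-membered ring or by opening of the dioxolane before the Breslow intermediate is trapped. The fallback sets out from diol 14 and comes back at 16; it closes the same ring by a reversible nitroaldol reaction in which C8 arrives as a nitronate. Appel iodination of the primary alcohol of 14 (I2, PPh3, imidazole, 0 °C) should give (2RS,3R)-3-[(tert-butyldimethylsilyl)oxy]-4-[2-(2-iodoethyl)-1,3-dioxolan-2-yl]butan-2-ol F1. Displacement with sodium nitrite in DMF should give the nitro alcohol (2RS,3R)-3-[(tert-butyldimethylsilyl)oxy]-4-[2-(2-nitroethyl)-1,3-dioxolan-2-yl]butan-2-ol F2. Dess–Martin oxidation should give the nitro ketone (3R)-3-[(tert-butyldimethylsilyl)oxy]-4-[2-(2-nitroethyl)-1,3-dioxolan-2-yl]butan-2-one F3. Catalytic DBU then closes the ring by a 6-exo Henry reaction under thermodynamic control; the chair with the C6 silyloxy and C7 methyl groups equatorial and the hydroxyl axial, hence cis to C6–O, should dominate. This gives (8S,9R)-9-[(tert-butyldimethylsilyl)oxy]-8-methyl-7-nitro-1,4-dioxaspiro[4.5]decan-8-ol F4, where the 8S descriptor denotes the same geometry as 8R in 16 because the priorities change. An oxidative Nef reaction (KOtBu, −78 °C, then dimethyldioxirane) turns C8–NO2 into the ketone and delivers 16. The nitro group is far more acidic than C6–H, so C6 is not endangered.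

Step 13. Iodination may stall at the β,β-disubstituted enone, or be diverted by iodine uptake at the enyne or by 1,6-addition of pyridine. The fallback sets out from dione 17 and comes back at 25 through 24; the halogen is placed on C8a while that carbon is still the nucleophilic centre of the dione. N-Bromosuccinimide (CH2Cl2, 0 °C) should give (4R,5R)-2-bromo-5-[(tert-butyldimethylsilyl)oxy]-4-hydroxy-4-methylcyclohexane-1,3-dione F5. PhNTf2/Et3N should then give the bromo enol triflate (4R,5R)-2-bromo-5-[(tert-butyldimethylsilyl)oxy]-4-hydroxy-4-methyl-3-oxocyclohex-1-en-1-yl trifluoromethanesulfonate F6, by the same regiochemical argument as in step 10. Sonogashira coupling with 20 at room temperature should engage only the vinylogous acyl triflate and leave the α-bromide, giving (5R,6R)-2-bromo-5-[(tert-butyldimethylsilyl)oxy]-3-{(3E)-5-[(tert-butyldiphenylsilyl)oxy]pent-3-en-1-yn-1-yl}-6-hydroxy-6-methylcyclohex-2-en-1-one F7. Stille coupling of F7 with 23 at 90 °C, followed by DBU as in step 14, should give 24 and then 25.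

Step 17. Acyl transfer from the di-ortho-substituted aroyl chloride to the hindered C6 hydroxyl may be too slow, so that the acid chloride is lost to hydrolysis or desilylation first. The fallback sets out from 27 and 26 and comes back at 31; the acyl group is delivered from a benzodioxinone, whose ring-held carbonyl is opened readily by alkoxides. Orsellinic acid 27 with acetone and TFAA/TFA should give 7-hydroxy-2,2,5-trimethyl-4H-1,3-benzodioxin-4-one F8. Silylation (TBSCl, imidazole) should give 7-[(tert-butyldimethylsilyl)oxy]-2,2,5-trimethyl-4H-1,3-benzodioxin-4-one F9. The sodium alkoxide of 26 (NaHMDS, 1 equiv, THF, −78 → 0 °C, AcOH quench) should open F9 with loss of acetone to give (6R,7R)-3-{(1E)-3-[(tert-butyldiphenylsilyl)oxy]prop-1-en-1-yl}-7-hydroxy-7-methyl-8-oxo-5,6,7,8-tetrahydro-1H-isochromen-6-yl 4-[(tert-butyldimethylsilyl)oxy]-2-hydroxy-6-methylbenzoate F10, with the ortho hydroxyl already free. The conditions of step 18 then give 31.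

**Further compounds**

F1 | step 8 | (2RS,3R)-3-[(tert-butyldimethylsilyl)oxy]-4-[2-(2-iodoethyl)-1,3-dioxolan-2-yl]butan-2-ol | CC(O)[C@H](O[Si](C)(C)C(C)(C)C)CC1(CCI)OCCO1
F2 | step 8 | (2RS,3R)-3-[(tert-butyldimethylsilyl)oxy]-4-[2-(2-nitroethyl)-1,3-dioxolan-2-yl]butan-2-ol | CC(O)[C@H](O[Si](C)(C)C(C)(C)C)CC1(CC[N+](=O)[O-])OCCO1
F3 | step 8 | (3R)-3-[(tert-butyldimethylsilyl)oxy]-4-[2-(2-nitroethyl)-1,3-dioxolan-2-yl]butan-2-one | CC(=O)[C@H](O[Si](C)(C)C(C)(C)C)CC1(CC[N+](=O)[O-])OCCO1
F4 | step 8 | (8S,9R)-9-[(tert-butyldimethylsilyl)oxy]-8-methyl-7-nitro-1,4-dioxaspiro[4.5]decan-8-ol | CC(C)(C)[Si](C)(C)O[C@@H]1CC2(OCCO2)CC([N+](=O)[O-])[C@]1(C)O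
F5 | step 13 | (4R,5R)-2-bromo-5-[(tert-butyldimethylsilyl)oxy]-4-hydroxy-4-methylcyclohexane-1,3-dione | CC(C)(C)[Si](C)(C)O[C@@H]1CC(=O)C(Br)C(=O)[C@]1(C)O
F6 | step 13 | (4R,5R)-2-bromo-5-[(tert-butyldimethylsilyl)oxy]-4-hydroxy-4-methyl-3-oxocyclohex-1-en-1-yl trifluoromethanesulfonate | CC(C)(C)[Si](C)(C)O[C@@H]1CC(OS(=O)(=O)C(F)(F)F)=C(Br)C(=O)[C@]1(C)O
F7 | step 13 | (5R,6R)-2-bromo-5-[(tert-butyldimethylsilyl)oxy]-3-{(3E)-5-[(tert-butyldiphenylsilyl)oxy]pent-3-en-1-yn-1-yl}-6-hydroxy-6-methylcyclohex-2-en-1-one | CC(C)(C)[Si](C)(C)O[C@@H]1CC(C#C/C=C/CO[Si](c2ccccc2)(c2ccccc2)C(C)(C)C)=C(Br)C(=O)[C@]1(C)O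
F8 | step 17 | 7-hydroxy-2,2,5-trimethyl-4H-1,3-benzodioxin-4-one | Cc1cc(O)cc2OC(C)(C)OC(=O)c12
F9 | step 17 | 7-[(tert-butyldimethylsilyl)oxy]-2,2,5-trimethyl-4H-1,3-benzodioxin-4-one | Cc1cc(O[Si](C)(C)C(C)(C)C)cc2OC(C)(C)OC(=O)c12
F10 | step 17 | (6R,7R)-3-{(1E)-3-[(tert-butyldiphenylsilyl)oxy]prop-1-en-1-yl}-7-hydroxy-7-methyl-8-oxo-5,6,7,8-tetrahydro-1H-isochromen-6-yl 4-[(tert-butyldimethylsilyl)oxy]-2-hydroxy-6-methylbenzoate | Cc1cc(O[Si](C)(C)C(C)(C)C)cc(O)c1C(=O)O[C@@H]1CC2=C(COC(/C=C/CO[Si](c3ccccc3)(c3ccccc3)C(C)(C)C)=C2)C(=O)[C@]1(C)O
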